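**Retrosynthetic overview**

1. Isomuronic acid ⇐ its methyl ester (acid hydrolysis) ⇐ the acyclic (R)-2-methyl-18-oxononadeca-2,3-dienoic acid, by one palladium-catalysed cyclization–methoxycarbonylation that closes the only ring (the butenolide, through its O1–C5 bond), sets C5 and attaches the carboxyl carbon to C4.
2. Enabling feature (furan-2(5H)-one numbering): ring atoms C2(=O)–C3(CH3)=C4–C5(H)(chain) are C1–C4 of a 2,3-allenoic acid. Ring C4, the carbon bearing the exocyclic CO2H, is the central allene carbon and becomes a C–Pd bond that takes up CO; the C3=C4 ring alkene is the surviving half of the cumulene, and the allene axis becomes the C5 centre.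
3. Allenoic acid ⇐ (S)-propargylic mesylate (anti-SN2′ hydroxycarbonylation with zerovalent palladium, centre-to-axis transfer) ⇐ (S)-carbinol from asymmetric transfer hydrogenation of an ynone.
4. Carbon skeleton: ω-pentadecalactone (C15) + propynyl Grignard (C3) + methyl Grignard (C1) + two CO; a Weinreb amide carries the latent methyl ketone until the carbinol is in place, so no protecting groups are needed.

Key step: step 9

Remark: the ring stereocentre of the target is (R); it is assumed that the (S,S)-configured ruthenium catalyst reduces the alkynyl ketone with the same sense as an aryl ketone (alkynyl in the place of aryl), giving the (S)-carbinol that the stereochemical relay requires.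

**Step 1**
Reactants: 1 ω-pentadecalactone (oxacyclohexadecan-2-one)
Product: 2 15-hydroxy-N-methoxy-N-methylpentadecanamide
Conditions: MeNH(OMe)·HCl, i-PrMgCl, THF, −20 → 0 °C
Reagents that add atoms: N,O-dimethylhydroxylamine hydrochloride, CNOC.Cl
Why: Aminolysis of the lactone by the chloromagnesium amide of N,O-dimethylhydroxylamine (Weinreb amide formation from an ester) should open the macrocycle and stop at the amide, freeing the primary alcohol.

**Step 2**
Reactants: 2 15-hydroxy-N-methoxy-N-methylpentadecanamide
Product: 3 N-methoxy-N-methyl-15-oxopentadecanamide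
Conditions: TEMPO (10 mol %), PhI(OAc)2, CH2Cl2, rt
Reagents that add atoms: none
Why: The TEMPO/oxoammonium oxidation of a primary alcohol should stop cleanly at the aldehyde and leave the Weinreb amide untouched.

**Step 3**
Reactants: 3 N-methoxy-N-methyl-15-oxopentadecanamide
Product: 4 rac-15-hydroxy-N-methoxy-N-methyloctadec-16-ynamide
Conditions: CH3C≡CMgBr (1.1 equiv), THF, −78 → −20 °C; then H2O
Reagents that add atoms: 1-propynylmagnesium bromide, CC#C[Mg]Br
Why: Grignard 1,2-addition should occur at the aldehyde only, since a Weinreb amide is inert to an alkynylmagnesium reagent at low temperature; the racemic carbinol is acceptable because the centre is erased in step 4.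

**Step 4**
Reactants: 4 rac-15-hydroxy-N-methoxy-N-methyloctadec-16-ynamide
Product: 5 N-methoxy-N-methyl-15-oxooctadec-16-ynamide
Conditions: Dess–Martin periodinane, CH2Cl2, 0 °C → rt
Reagents that add atoms: none
Why: Dess–Martin oxidation of a propargylic alcohol should give the conjugated ynone under neutral conditions without touching the amide or the alkyne.

**Step 5**
Reactants: 5 N-methoxy-N-methyl-15-oxooctadec-16-ynamide
Product: 6 (S)-15-hydroxy-N-methoxy-N-methyloctadec-16-ynamide
Conditions: Ru[(S,S)-TsDPEN](p-cymene) (amido complex, 1 mol %), i-PrOH, rt
Reagents that add atoms: none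
Why: Noyori asymmetric transfer hydrogenation of an alkynyl ketone should deliver hydride through the six-membered metal–ligand bifunctional transition state with the alkynyl group in the aryl position, setting the (S)-carbinol, while the base-free catalyst spares the ynone and the amide.

**Step 6**
Reactants: 6 (S)-15-hydroxy-N-methoxy-N-methyloctadec-16-ynamide
Product: 7 (S)-16-hydroxynonadec-17-yn-2-one
Conditions: MeMgBr (3 equiv), THF, 0 °C; then H2O
Reagents that add atoms: methylmagnesium bromide, C[Mg]Br
Why: In the Weinreb ketone synthesis the stable magnesium chelate should prevent over-addition and release the methyl ketone on work-up, the carbinol being carried as its alkoxide without risk to the stereocentre.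

**Step 7**
Reactants: 7 (S)-16-hydroxynonadec-17-yn-2-one
Product: 8 (S)-18-oxononadec-2-yn-4-yl methanesulfonate
Conditions: MsCl, Et3N, CH2Cl2, −78 → 0 °C
Reagents that add atoms: methanesulfonyl chloride, CS(=O)(=O)Cl
Why: O-Sulfonylation forms only the O–S bond, so the (S) configuration is retained and the distal ketone is not affected; the mesylate should be used directly.

**Step 8**
Reactants: 8 (S)-18-oxononadec-2-yn-4-yl methanesulfonate
Product: 9 (R)-2-methyl-18-oxononadeca-2,3-dienoic acid
Conditions: Pd(PPh3)4 (5 mol %), CO (1 atm), THF/H2O (10:1), rt
Reagents that add atoms: carbon monoxide, [C-]#[O+]; water, O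
Why: Palladium-catalysed carbonylation of a propargylic mesylate should proceed by anti-SN2′ oxidative addition of zerovalent palladium, CO insertion with retention and hydrolysis, so the (S) carbinol centre is relayed stereospecifically into the (R) allene axis of the 2,3-allenoic acid.

**Step 9**
Reactants: 9 (R)-2-methyl-18-oxononadeca-2,3-dienoic acid
Product: 12 methyl (R)-4-methyl-5-oxo-2-(14-oxopentadecyl)-2,5-dihydrofuran-3-carboxylate, via 4-palladated butenolide 10 (not isolated), via acylpalladium complex 11 (not isolated)
Conditions: Pd(OCOCF3)2 (5 mol %), p-benzoquinone (1.5 equiv), CO (1 atm), MeOH, 0 °C → rt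
Reagents that add atoms: carbon monoxide, [C-]#[O+]; methanol, CO
Why: Proposed new method: divalent palladium binds the C3=C4 π bond of 9 on the face away from the acid, the carboxyl oxygen adds to C4 to give the ring-closed σ-vinylpalladium 10 (palladium on the future ring C4), CO insertion gives 11, methanolysis releases ester 12 and zerovalent palladium, and p-benzoquinone restores divalent palladium. The closest known reactions are the cyclization–methoxycarbonylation of allenyl ketones to furan-3-carboxylates (the same 5-endo oxypalladation followed by CO/MeOH capture) and the PdCl2-catalysed cyclization–coupling reactions of 2,3-allenoic acids, which trap the same furanonyl–palladium species with carbon electrophiles; the combination of the two on an allenoic acid is what is new. The single ring is closed in a 5-endo-trig anti-oxypalladation, oxygen attacking the allene terminus. The C5 stereocentre is set by axis-to-centre chirality transfer, because the carboxyl group lies in the plane of the C3=C4 π orbital and can reach only one face of C4, so the (R) axis should give (R)-C5 irrespective of how the metal is bound. The step needs oxygen to attack C4 only, and the two-atom carboxyl tether on C2 secures this, since attack at C3 would require a four-membered ring. It also needs CO capture of 10 to outrun protodepalladation, oxidative dimerization and allene racemization, for which the fully substituted, β-hydrogen-free vinylpalladium, the CO atmosphere, methanol as solvent and a halide-free, base-free medium (which also protects the acidic C5–H of 12) are relied on.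

**Step 10**
Reactants: 12 methyl (R)-4-methyl-5-oxo-2-(14-oxopentadecyl)-2,5-dihydrofuran-3-carboxylate
Product: 13 isomuronic acid, (R)-4-methyl-5-oxo-2-(14-oxopentadecyl)-2,5-dihydrofuran-3-carboxylic acid
Conditions: 6 M HCl, 1,4-dioxane, 90 °C
Reagents that add atoms: water, O
Why: Acid-catalysed ester hydrolysis (AAC2) should free the carboxylic acid without any base, so the γ-proton at C5 is never removed, and any ring-opened hydroxy acid must reclose because the Z-alkene holds carboxyl and carbinol together.

**Compound list**

1 | ω-pentadecalactone (oxacyclohexadecan-2-one) | O=C1CCCCCCCCCCCCCCO1 | starting material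
2 | 15-hydroxy-N-methoxy-N-methylpentadecanamide | CON(C)C(=O)CCCCCCCCCCCCCCO | intermediate
3 | N-methoxy-N-methyl-15-oxopentadecanamide | CON(C)C(=O)CCCCCCCCCCCCCC=O | intermediate
4 | rac-15-hydroxy-N-methoxy-N-methyloctadec-16-ynamide | CON(C)C(=O)CCCCCCCCCCCCCC(O)C#CC | intermediate
5 | N-methoxy-N-methyl-15-oxooctadec-16-ynamide | CON(C)C(=O)CCCCCCCCCCCCCC(=O)C#CC | intermediate
6 | (S)-15-hydroxy-N-methoxy-N-methyloctadec-16-ynamide | CON(C)C(=O)CCCCCCCCCCCCC[C@H](O)C#CC | intermediate
7 | (S)-16-hydroxynonadec-17-yn-2-one | CC(=O)CCCCCCCCCCCCC[C@H](O)C#CC | intermediate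
8 | (S)-18-oxononadec-2-yn-4-yl methanesulfonate | CC(=O)CCCCCCCCCCCCC[C@H](OS(C)(=O)=O)C#CC | intermediate
9 | (R)-2-methyl-18-oxononadeca-2,3-dienoic acid (R allene axis) | OC(=O)C(C)=[C@]=C([H])CCCCCCCCCCCCCC(C)=O | intermediate
10 | [(R)-4-methyl-5-oxo-2-(14-oxopentadecyl)-2,5-dihydrofuran-3-yl]palladium trifluoroacetate (4-palladated butenolide) | CC(=O)CCCCCCCCCCCCC[C@H]1OC(=O)C(C)=C1[Pd]OC(=O)C(F)(F)F | intermediate
11 | [(R)-4-methyl-5-oxo-2-(14-oxopentadecyl)-2,5-dihydrofuran-3-carbonyl]palladium trifluoroacetate (acylpalladium complex) | CC(=O)CCCCCCCCCCCCC[C@H]1OC(=O)C(C)=C1C(=O)[Pd]OC(=O)C(F)(F)F | intermediate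
12 | methyl (R)-4-methyl-5-oxo-2-(14-oxopentadecyl)-2,5-dihydrofuran-3-carboxylate | CC(=O)CCCCCCCCCCCCC[C@H]1OC(=O)C(C)=C1C(=O)OC | intermediate
13 | isomuronic acid, (R)-4-methyl-5-oxo-2-(14-oxopentadecyl)-2,5-dihydrofuran-3-carboxylic acid | CC(=O)CCCCCCCCCCCCC[C@H]1OC(=O)C(C)=C1C(=O)O | target

**Step count and risks**

Total step count: 10. Longest linear sequence: 10 steps (fully linear from 1).

Steps most likely to fail:

1. Step 9 (proposed new method). The vinylpalladium intermediate may be lost to protodepalladation or oxidative dimerization before it takes up CO, or the allene may racemize by reversible palladation before ring closure. Fallback by known chemistry, setting out from 9: iodolactonization of the 2,3-allenoic acid (I2, MeCN, rt), which follows the same axis-to-centre transfer, should give (R)-4-iodo-3-methyl-5-(14-oxopentadecyl)furan-2(5H)-one F1. Palladium-catalysed methoxycarbonylation of this vinyl iodide (Pd(OAc)2, PPh3, CO 1 atm, MeOH, NaOAc, DMF, 50 °C) should then give 12, where the route is rejoined.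

2. Step 8. The axial configuration may erode through palladium-for-palladium exchange on the allenyl intermediate, and the free acid may cycloisomerize prematurely under palladium to the butenolide lacking the C4 carboxyl. Fallback, setting out from 8: the carbonylation is run with 2-(trimethylsilyl)ethanol in place of water (Pd(PPh3)4, CO, THF), so that the allene is formed as an ester that cannot lactonize, 2-(trimethylsilyl)ethyl (R)-2-methyl-18-oxononadeca-2,3-dienoate F2. After removal of palladium the acid is released separately by fluoride-induced fragmentation (Bu4NF, THF, 0 °C), coming back to the route at 9.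

3. Step 10. Hydrolysis of the hindered, conjugated ester may be slow, and forcing it may epimerize C5 through the dienol or cause acid-mediated self-condensation of the methyl ketone. Fallback, setting out from 9: the cyclization–carbonylation of step 9 is run with 2-(trimethylsilyl)ethanol (10 equiv, THF) in place of methanol to give 2-(trimethylsilyl)ethyl (R)-4-methyl-5-oxo-2-(14-oxopentadecyl)-2,5-dihydrofuran-3-carboxylate F3. Its ester is cleaved without hydrolysis by β-silyl fragmentation (CF3CO2H, CH2Cl2, rt), coming back to the route at 13.

**Further compounds**

F1 | step 9 | (R)-4-iodo-3-methyl-5-(14-oxopentadecyl)furan-2(5H)-one | CC(=O)CCCCCCCCCCCCC[C@H]1OC(=O)C(C)=C1I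
F2 | step 8 | 2-(trimethylsilyl)ethyl (R)-2-methyl-18-oxononadeca-2,3-dienoate | C[Si](C)(C)CCOC(=O)C(C)=[C@]=C([H])CCCCCCCCCCCCCC(C)=O
F3 | step 10 | 2-(trimethylsilyl)ethyl (R)-4-methyl-5-oxo-2-(14-oxopentadecyl)-2,5-dihydrofuran-3-carboxylate | CC(=O)CCCCCCCCCCCCC[C@H]1OC(=O)C(C)=C1C(=O)OCC[Si](C)(C)C
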